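**Retrosynthetic overview**
1. Target 38 ⇐ 9‑O‑desilylation and ene‑type allylic chlorination (C6–Cl, C5=C16) of the 4,8‑epoxy‑5‑ene 36.
2. The tetrahydropyran (4,8‑ether) is the last ring formed, by transannular allylic etherification of macrocycle 35; the ten‑membered carbocycle is closed just before it by a Nozaki–Hiyama–Kishi coupling (C4–C5).
3. The C2/C3 syn‑diol and C4 come from a Brown γ‑alkoxyallylboration of a C2 aldehyde; C11(OH)CH2OAc comes from a Corey–Chaykovsky epoxide opened by acetate.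
4. C1 (quaternary), C10 and C9 are set in one three‑component coupling: Me2CuLi addition to enone 6 (cyclohexane ring bought), then aldol with lactone aldehyde 22.
5. The γ‑lactone is the first ring made: Evans aldol (C8, C17), Seebach dioxolanone aldol with (Z)‑3‑iodobut‑2‑enal (C7), lactonisation.

Assumption: the target is exactly the given SMILES, (1R,2R,3R,4R,6S,7R,8R,9S,10S,11S,14S,17R) in briarane numbering (C15 = methyl on C1, C16 = exocyclic carbon on C5, C17/C18/C19 = lactone CH, its methyl, the carbonyl, C20 = carbon on C11), used for all locants below.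

**Route**

Step 1
Reactants: 1 3-ethoxycyclohex-2-en-1-one
Product: 2 rac-3-ethoxy-6-hydroxycyclohex-2-en-1-one
Conditions: LiN(iPr)2, THF, −78 °C; 3-phenyl-2-(phenylsulfonyl)oxaziridine; H2O
Reagents that add atoms: 3-phenyl-2-(phenylsulfonyl)oxaziridine, O=S(=O)(N1OC1c1ccccc1)c1ccccc1
Why: Kinetic deprotonation of the vinylogous ester at the alpha‑prime CH2 and electrophilic enolate hydroxylation (Davis oxidation) give the racemic acyloin that becomes C14–O.

Step 2
Reactants: 2 rac-3-ethoxy-6-hydroxycyclohex-2-en-1-one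
Product: 3 (S)-3-ethoxy-6-hydroxycyclohex-2-en-1-one
Conditions: Amano lipase PS, vinyl acetate, MTBE, 30 °C, to ca. 55% conversion
Reagents that add atoms: none
Why: Lipase kinetic resolution by O‑acetylation; by the Kazlauskas rule (conjugated carbonyl side = large group) the (R)‑alcohol is acylated and the (S)‑alcohol is recovered (at most 50%).

Step 3
Reactants: 3 (S)-3-ethoxy-6-hydroxycyclohex-2-en-1-one
Product: 4 (S)-3-ethoxy-6-(triethylsilyloxy)cyclohex-2-en-1-one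
Conditions: TESCl, imidazole, DMF, 0 °C
Reagents that add atoms: chlorotriethylsilane, CC[Si](Cl)(CC)CC
Why: Standard silylation; TES is chosen so that it can later be removed beside a hindered TBS ether.

Step 4
Reactants: 4 (S)-3-ethoxy-6-(triethylsilyloxy)cyclohex-2-en-1-one
Product: 6 (S)-3-(1,3-dithian-2-yl)-4-(triethylsilyloxy)cyclohex-2-en-1-one, via carbinol adduct 5 (not isolated)
Conditions: 1,3-dithiane, n-BuLi, THF, −30 °C; add 4, −78 to 0 °C; H2O; oxalic acid (cat.), wet THF, rt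
Reagents that add atoms: 2-lithio-1,3-dithiane, [Li]C1SCCCS1; water, O
Why: Stork–Danheiser sequence (1,2‑addition, then enol ether hydrolysis and dehydration) transposes the enone and puts the masked C2 aldehyde on C1 next to the untouched C14 stereocentre.

Step 5
Reactants: 7 but-2-yn-1-ol
Product: 9 (Z)-3-iodobut-2-en-1-ol, via cyclic vinylalanate 8 (not isolated)
Conditions: NaAlH2(OCH2CH2OMe)2, THF, 0 °C to rt; I2, −78 °C
Reagents that add atoms: iodine, [I][I]
Why: Hydroxyl‑directed trans‑hydroalumination and iodinolysis with retention give the Z iodide (iodine cis to CH2OH).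

Step 6
Reactants: 9 (Z)-3-iodobut-2-en-1-ol
Product: 10 (Z)-3-iodobut-2-enal
Conditions: MnO2, CH2Cl2, rt
Reagents that add atoms: none
Why: Mild allylic alcohol oxidation that keeps the Z geometry.

Step 7
Reactants: 11 (R)-4-benzyl-3-propanoyl-1,3-oxazolidin-2-one; 12 ethyl glyoxylate
Product: 14 (R)-4-benzyl-3-[(2R,3R)-4-ethoxy-3-hydroxy-2-methyl-4-oxobutanoyl]-1,3-oxazolidin-2-one, via dibutylboron enolate 13 (not isolated)
Conditions: Bu2BOTf, iPr2NEt, CH2Cl2, 0 °C; 12, −78 to 0 °C; H2O2, pH 7 buffer, MeOH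
Reagents that add atoms: none
Why: Evans syn aldol through the Z boron enolate and a Zimmerman–Traxler chair; the (R)‑benzyl auxiliary gives (2R,3R), which sets C17 and C8 with methyl and hydroxyl syn.

Step 8
Reactants: 14 (R)-4-benzyl-3-[(2R,3R)-4-ethoxy-3-hydroxy-2-methyl-4-oxobutanoyl]-1,3-oxazolidin-2-one
Product: 15 (2R,3R)-2-hydroxy-3-methylbutanedioic acid
Conditions: LiOH, H2O2, THF/H2O, 0 °C to rt; Na2SO3; HCl
Reagents that add atoms: lithium hydroxide, [Li+].[OH-]; hydrogen peroxide, OO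
Why: Hydroperoxide cleavage of the imide and saponification of the ethyl ester; no stereocentre is touched.

Step 9
Reactants: 15 (2R,3R)-2-hydroxy-3-methylbutanedioic acid
Product: 16 (2R)-2-[(2R,4R)-2-tert-butyl-5-oxo-1,3-dioxolan-4-yl]propanoic acid
Conditions: pivalaldehyde, TsOH·H2O (cat.), H2SO4 (cat.), pentane, reflux, Dean–Stark
Reagents that add atoms: pivalaldehyde, CC(C)(C)C=O
Why: Acetalisation of the α‑hydroxy acid gives the five‑membered dioxolanone with tert‑butyl cis to the side chain (thermodynamic acetal), the relay centre for self‑regeneration of the C8 stereocentre.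

Step 10
Reactants: 16 (2R)-2-[(2R,4R)-2-tert-butyl-5-oxo-1,3-dioxolan-4-yl]propanoic acid; 10 (Z)-3-iodobut-2-enal
Product: 19 (2R,5S,6S,9R)-2-tert-butyl-6-[(Z)-2-iodoprop-1-enyl]-9-methyl-1,3,7-trioxaspiro[4.4]nonane-4,8-dione, via dilithium enolate carboxylate 17 (not isolated), via aldol hydroxy acid 18 (not isolated)
Conditions: LiN(SiMe3)2 (2.2 equiv), THF, −78 °C; 10; HCl (aq); TsOH (cat.), CH2Cl2, rt
Reagents that add atoms: none
Why: Aldol of the dioxolanone enolate: the enal adds anti to tert‑butyl (C8, overall retention) through a Zimmerman–Traxler chair with the alkenyl group equatorial (C7), and acid closes the γ‑lactone with alkenyl, O8 and C18 all cis.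

Step 11
Reactants: 19 (2R,5S,6S,9R)-2-tert-butyl-6-[(Z)-2-iodoprop-1-enyl]-9-methyl-1,3,7-trioxaspiro[4.4]nonane-4,8-dione
Product: 21 (2S,3S,4R)-3-hydroxy-2-[(Z)-2-iodoprop-1-enyl]-4-methyl-5-oxooxolane-3-carbaldehyde, via lactol 20 (not isolated)
Conditions: iBu2AlH (1.05 equiv), CH2Cl2, −78 °C; KNaC4H4O6 (aq); Et3N (cat.), CH2Cl2, rt
Reagents that add atoms: none
Why: Half‑reduction of the more electrophilic acylal‑type dioxolanone carbonyl in preference to the hindered γ‑lactone; the lactol collapses with loss of pivalaldehyde to the non‑enolisable α‑hydroxy aldehyde (C9).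

Step 12
Reactants: 21 (2S,3S,4R)-3-hydroxy-2-[(Z)-2-iodoprop-1-enyl]-4-methyl-5-oxooxolane-3-carbaldehyde
Product: 22 (2S,3S,4R)-2-[(Z)-2-iodoprop-1-enyl]-4-methyl-5-oxo-3-(triethylsilyloxy)oxolane-3-carbaldehyde
Conditions: TESOTf, 2,6-lutidine, CH2Cl2, −78 to 0 °C
Reagents that add atoms: triethylsilyl triflate, CC[Si](CC)(CC)OS(=O)(=O)C(F)(F)F
Why: Silyl triflate silylation of the tertiary alcohol; the aldehyde has no α‑hydrogen and cannot epimerise.

Step 13
Reactants: 6 (S)-3-(1,3-dithian-2-yl)-4-(triethylsilyloxy)cyclohex-2-en-1-one; 22 (2S,3S,4R)-2-[(Z)-2-iodoprop-1-enyl]-4-methyl-5-oxo-3-(triethylsilyloxy)oxolane-3-carbaldehyde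
Product: 25 9-hydroxy-11-oxo aldol adduct (C1 dithianyl; 8,14-bis-OTES), via lithium enolate 23 (not isolated), via titanium enolate 24 (not isolated)
Conditions: Me2CuLi (from MeLi, CuI), Et2O, −40 to 0 °C; ClTi(OiPr)3, THF, −78 °C; 22, −78 to −30 °C
Reagents that add atoms: lithium dimethylcuprate (Me2CuLi), [Li+].C[Cu-]C
Why: Three‑component conjugate addition–aldol: the cuprate adds anti to the C14 silyloxy group (C1, methyl trans to OTES), and the regiodefined titanium enolate attacks the aldehyde anti to the dithianyl group (C10) through a syn‑selective aldol transition state (C9).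

Step 14
Reactants: 25 9-hydroxy-11-oxo aldol adduct (C1 dithianyl; 8,14-bis-OTES)
Product: 26 9-OTBS 11-ketone (C1 dithianyl; 8,14-bis-OTES)
Conditions: TBSOTf, 2,6-lutidine, CH2Cl2, −78 °C
Reagents that add atoms: tert-butyldimethylsilyl triflate, CC(C)(C)[Si](C)(C)OS(=O)(=O)C(F)(F)F
Why: Non‑basic silylation of the β‑hydroxy ketone blocks retro‑aldol and masks O9 until the last step.

Step 15
Reactants: 26 9-OTBS 11-ketone (C1 dithianyl; 8,14-bis-OTES)
Product: 27 11,20-epoxide (9-OTBS; 8,14-bis-OTES; C1 dithianyl)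
Conditions: Me3S(O)I, NaH, DMSO/THF, rt
Reagents that add atoms: trimethylsulfoxonium iodide, C[S+](C)(C)=O.[I-]
Why: Corey–Chaykovsky epoxidation; the reversibly adding sulfoxonium ylide delivers CH2 equatorially, so the oxygen is axial on the face of the C1 methyl (C11).

Step 16
Reactants: 27 11,20-epoxide (9-OTBS; 8,14-bis-OTES; C1 dithianyl)
Product: 28 11-hydroxy-20-acetate (9-OTBS; 8,14-bis-OTES; C1 dithianyl)
Conditions: CsOAc, 18-crown-6, DMF, 90 °C; H2O
Reagents that add atoms: caesium acetate (CsOAc), CC(=O)[O-].[Cs+]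
Why: SN2 opening of the 1,1‑disubstituted epoxide by acetate at the primary carbon C20 leaves the C11 tertiary alcohol configuration intact.

Step 17
Reactants: 28 11-hydroxy-20-acetate (9-OTBS; 8,14-bis-OTES; C1 dithianyl)
Product: 29 C2 aldehyde (20-OAc; 11-OH; 9-OTBS; 8,14-bis-OTES)
Conditions: MeI, CaCO3, MeCN/H2O (9:1), 50 °C
Reagents that add atoms: water, O
Why: S‑alkylative hydrolysis of the dithiane unmasks the non‑enolisable neopentyl aldehyde.

Step 18
Reactants: 29 C2 aldehyde (20-OAc; 11-OH; 9-OTBS; 8,14-bis-OTES)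
Product: 30 (2R,3R)-2-hydroxy-3-(methoxymethoxy) terminal alkene
Conditions: allyl methoxymethyl ether, s-BuLi, THF, −78 °C; (−)-Ipc2BOMe; BF3·OEt2; 29, −78 °C to rt; NaBO3·4H2O
Reagents that add atoms: [(Z)-3-(methoxymethoxy)allyl]bis(isopinocampheyl)borane, COCO/C=C(/[H])CB([C@@H]1C[C@@H]2C[C@H]([C@H]1C)C2(C)C)[C@@H]1C[C@@H]2C[C@H]([C@H]1C)C2(C)C
Why: Brown asymmetric γ‑alkoxyallylboration; the Z reagent reacts through a chair transition state to give the syn (threo) diol monoether, and the isopinocampheyl groups from (+)‑α‑pinene set C2 as R, hence (2R,3R).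

Step 19
Reactants: 30 (2R,3R)-2-hydroxy-3-(methoxymethoxy) terminal alkene
Product: 31 (2R,3R)-2,3-diol (8,14-bis-OTES; 9-OTBS)
Conditions: Me2BBr, CH2Cl2, −78 °C; NaHCO3 (aq)
Reagents that add atoms: none
Why: Dimethylboron bromide cleaves the MOM acetal chemoselectively at low temperature; silyl ethers, esters and the lactone survive.

Step 20
Reactants: 31 (2R,3R)-2,3-diol (8,14-bis-OTES; 9-OTBS)
Product: 32 2,3,8,11,14-pentaol (9-OTBS; 20-OAc)
Conditions: HF·pyridine, pyridine, THF, 0 °C, 2 h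
Reagents that add atoms: none
Why: Fluoride desilylation removes both triethylsilyl ethers while the far more hindered 9‑O‑TBS ether stays.

Step 21
Reactants: 32 2,3,8,11,14-pentaol (9-OTBS; 20-OAc)
Product: 33 2,3,14,20-tetraacetate (8,11-diol; 9-OTBS; terminal alkene)
Conditions: Ac2O, DMAP (cat.), pyridine, CH2Cl2, 0 °C to rt
Reagents that add atoms: acetic anhydride, CC(=O)OC(C)=O
Why: DMAP‑catalysed acetylation esterifies the three secondary alcohols; the two tertiary alcohols (C8, C11) do not react under these conditions.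

Step 22
Reactants: 33 2,3,14,20-tetraacetate (8,11-diol; 9-OTBS; terminal alkene)
Product: 34 C4 aldehyde (2,3,14,20-tetraacetate; 9-OTBS; alkenyl iodide)
Conditions: OsO4 (2 mol %), NaIO4, 2,6-lutidine, dioxane/H2O (3:1), rt
Reagents that add atoms: osmium tetroxide (OsO4), O=[Os](=O)(=O)=O; sodium periodate (NaIO4), [Na+].[O-]I(=O)(=O)=O
Why: Lemieux–Johnson cleavage of the monosubstituted alkene gives the C4 aldehyde; the deactivated trisubstituted alkenyl iodide is not dihydroxylated.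

Step 23
Reactants: 34 C4 aldehyde (2,3,14,20-tetraacetate; 9-OTBS; alkenyl iodide)
Product: 35 ten-membered allylic alcohol (4-OH epimers; Z-5,6-alkene)
Conditions: CrCl2 (10 equiv), NiCl2 (2 mol %), DMSO/THF (3:1), rt, 2 mM, slow addition
Reagents that add atoms: none
Why: Intramolecular Nozaki–Hiyama–Kishi coupling; the alkenylchromium keeps the Z geometry, so C4 and C7 end up cis on the 5,6‑alkene, and the C4 carbinol configuration does not matter for the next step.

Step 24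
Reactants: 35 ten-membered allylic alcohol (4-OH epimers; Z-5,6-alkene)
Product: 36 4,8-epoxy-5-ene (9-OTBS)
Conditions: Re2O7 (5 mol %), CH2Cl2, 0 °C to rt
Reagents that add atoms: none
Why: Transannular dehydrative allylic etherification; perrhenate ionises the allylic alcohol reversibly and the tertiary 8‑OH traps C4 in a six‑membered ring, where the bridge allows only the 4R configuration, so both epimers converge.

Step 25
Reactants: 36 4,8-epoxy-5-ene (9-OTBS)
Product: 37 9-O-TBS ether of the target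
Conditions: Ca(OCl)2, CO2 (solid), CH2Cl2/H2O, 0 °C
Reagents that add atoms: calcium hypochlorite (Ca(OCl)2), [Ca+2].[O-]Cl.[O-]Cl
Why: Ene‑type allylic chlorination with HOCl; chlorine adds to C6 on the convex face anti to the five‑carbon bridge (6S) and the C5 cation loses a C16 proton to give the exocyclic alkene, since loss of the bridgehead H4 is not possible.

Step 26
Reactants: 37 9-O-TBS ether of the target
Product: 38 CNP0190959.1 (target)
Conditions: HF·pyridine (excess), THF, rt, 24 h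
Reagents that add atoms: none
Why: Fluoride desilylation of the hindered silyl ether frees the 9‑OH without touching the acetates, the lactone or the allylic chloride.

**Compound list**
1 | 3-ethoxycyclohex-2-en-1-one | CCOC1=CC(=O)CCC1 | starting material
2 | rac-3-ethoxy-6-hydroxycyclohex-2-en-1-one | CCOC1=CC(=O)C(O)CC1 | intermediate
3 | (S)-3-ethoxy-6-hydroxycyclohex-2-en-1-one | CCOC1=CC(=O)[C@@H](O)CC1 | intermediate
4 | (S)-3-ethoxy-6-(triethylsilyloxy)cyclohex-2-en-1-one | CCOC1=CC(=O)[C@@H](O[Si](CC)(CC)CC)CC1 | intermediate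
5 | (6S)-1-(1,3-dithian-2-yl)-3-ethoxy-6-(triethylsilyloxy)cyclohex-2-en-1-ol (carbinol adduct, both C1 epimers) | CCOC1=CC(O)(C2SCCCS2)[C@@H](O[Si](CC)(CC)CC)CC1 | intermediate (not isolated)
6 | (S)-3-(1,3-dithian-2-yl)-4-(triethylsilyloxy)cyclohex-2-en-1-one | O=C1C=C(C2SCCCS2)[C@@H](O[Si](CC)(CC)CC)CC1 | intermediate
7 | but-2-yn-1-ol | CC#CCO | starting material
8 | sodium 2,2-bis(2-methoxyethoxy)-3-methyl-2,5-dihydro-1,2-oxaluminol-2-uide (cyclic vinylalanate) | CC1=CCO[Al-]1(OCCOC)OCCOC.[Na+] | intermediate (not isolated)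
9 | (Z)-3-iodobut-2-en-1-ol | C/C([I])=C/CO | intermediate
10 | (Z)-3-iodobut-2-enal | C/C([I])=C/C=O | intermediate
11 | (R)-4-benzyl-3-propanoyl-1,3-oxazolidin-2-one | CCC(=O)N1C(=O)OC[C@H]1Cc1ccccc1 | starting material
12 | ethyl glyoxylate | CCOC(=O)C=O | starting material
13 | (Z)-dibutylboron enolate of 11 | C/C=C(/N1C(=O)OC[C@H]1Cc1ccccc1)OB(CCCC)CCCC | intermediate (not isolated)
14 | (R)-4-benzyl-3-[(2R,3R)-4-ethoxy-3-hydroxy-2-methyl-4-oxobutanoyl]-1,3-oxazolidin-2-one | CCOC(=O)[C@H](O)[C@@H](C)C(=O)N1C(=O)OC[C@H]1Cc1ccccc1 | intermediate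
15 | (2R,3R)-2-hydroxy-3-methylbutanedioic acid | C[C@@H](C(=O)O)[C@@H](O)C(=O)O | intermediate
16 | (2R)-2-[(2R,4R)-2-tert-butyl-5-oxo-1,3-dioxolan-4-yl]propanoic acid (tert-butyl cis to the side chain) | C[C@@H](C(=O)O)[C@H]1O[C@@H](C(C)(C)C)OC1=O | intermediate
17 | dilithium enolate carboxylate of 16 | C[C@@H](C(=O)[O-])C1=C([O-])O[C@H](C(C)(C)C)O1.[Li+].[Li+] | intermediate (not isolated)
18 | aldol hydroxy acid: 16 carrying at the dioxolanone α‑carbon (C8) a (1S,2Z)-1-hydroxy-3-iodobut-2-enyl group, anti to tert-butyl | C/C([I])=C/[C@H](O)[C@@]1(O[C@@H](C(C)(C)C)OC1=O)[C@@H](C)C(=O)O | intermediate (not isolated)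
19 | (2R,5S,6S,9R)-2-tert-butyl-6-[(Z)-2-iodoprop-1-enyl]-9-methyl-1,3,7-trioxaspiro[4.4]nonane-4,8-dione | C/C([I])=C/[C@@H]1OC(=O)[C@H](C)[C@@]1(O[C@@H](C(C)(C)C)O2)C2=O | intermediate
20 | lactol of 19 (dioxolanone C=O reduced to CH–OH, both anomers) | C/C([I])=C/[C@@H]1OC(=O)[C@H](C)[C@@]1(O[C@@H](C(C)(C)C)O2)C2O | intermediate (not isolated)
21 | (2S,3S,4R)-3-hydroxy-2-[(Z)-2-iodoprop-1-enyl]-4-methyl-5-oxooxolane-3-carbaldehyde | C/C([I])=C/[C@@H]1OC(=O)[C@H](C)[C@@]1(O)C=O | intermediate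
22 | (2S,3S,4R)-2-[(Z)-2-iodoprop-1-enyl]-4-methyl-5-oxo-3-(triethylsilyloxy)oxolane-3-carbaldehyde | C/C([I])=C/[C@@H]1OC(=O)[C@H](C)[C@@]1(O[Si](CC)(CC)CC)C=O | intermediate
23 | lithium enolate from methyl addition to 6 (C1 quaternary: methyl trans to OTES) | [Li]OC1=C[C@@](C)(C2SCCCS2)[C@@H](O[Si](CC)(CC)CC)CC1 | intermediate (not isolated)
24 | triisopropoxytitanium enolate corresponding to 23 | CC(C)O[Ti](OC(C)C)(OC(C)C)OC1=C[C@@](C)(C2SCCCS2)[C@@H](O[Si](CC)(CC)CC)CC1 | intermediate (not isolated)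
25 | aldol adduct: cyclohexanone (C11=O) with C1 methyl and 1,3-dithian-2-yl, 14-OTES, and at C10 the C9 carbinol bound to lactone carbon C8 (8-OTES; C7 (Z)-2-iodoprop-1-enyl; C17 methyl); stereocentres as in 38 | C/C([I])=C/[C@@H]1OC(=O)[C@H](C)[C@@]1(O[Si](CC)(CC)CC)[C@@H](O)[C@H]2C(=O)CC[C@H](O[Si](CC)(CC)CC)[C@]2(C)C3SCCCS3 | intermediate
26 | 9-O-TBS ether of 25 | C/C([I])=C/[C@@H]1OC(=O)[C@H](C)[C@@]1(O[Si](CC)(CC)CC)[C@@H](O[Si](C)(C)C(C)(C)C)[C@H]2C(=O)CC[C@H](O[Si](CC)(CC)CC)[C@]2(C)C3SCCCS3 | intermediate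
27 | 11,20-spiro-epoxide of 26 (epoxide oxygen axial, on the face of the C1 methyl) | C/C([I])=C/[C@@H]1OC(=O)[C@H](C)[C@@]1(O[Si](CC)(CC)CC)[C@@H](O[Si](C)(C)C(C)(C)C)[C@H]2[C@]4(CO4)CC[C@H](O[Si](CC)(CC)CC)[C@]2(C)C3SCCCS3 | intermediate
28 | 11-hydroxy-20-acetoxy compound from 27 (11S) | C/C([I])=C/[C@@H]1OC(=O)[C@H](C)[C@@]1(O[Si](CC)(CC)CC)[C@@H](O[Si](C)(C)C(C)(C)C)[C@H]2[C@](O)(COC(C)=O)CC[C@H](O[Si](CC)(CC)CC)[C@]2(C)C3SCCCS3 | intermediate
29 | C2 aldehyde (dithiane of 28 hydrolysed; CHO on quaternary C1) | C/C([I])=C/[C@@H]1OC(=O)[C@H](C)[C@@]1(O[Si](CC)(CC)CC)[C@@H](O[Si](C)(C)C(C)(C)C)[C@H]2[C@](O)(COC(C)=O)CC[C@H](O[Si](CC)(CC)CC)[C@]2(C)C=O | intermediate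
30 | (2R,3R)-2-hydroxy-3-(methoxymethoxy) compound: 29 extended at C2 by CH(OMOM)CH=CH2 | C/C([I])=C/[C@@H]1OC(=O)[C@H](C)[C@@]1(O[Si](CC)(CC)CC)[C@@H](O[Si](C)(C)C(C)(C)C)[C@H]2[C@](O)(COC(C)=O)CC[C@H](O[Si](CC)(CC)CC)[C@]2(C)[C@@H](O)[C@H](OCOC)C=C | intermediate
31 | (2R,3R)-2,3-diol (MOM removed; 8,14-bis-OTES; 9-OTBS) | C/C([I])=C/[C@@H]1OC(=O)[C@H](C)[C@@]1(O[Si](CC)(CC)CC)[C@@H](O[Si](C)(C)C(C)(C)C)[C@H]2[C@](O)(COC(C)=O)CC[C@H](O[Si](CC)(CC)CC)[C@]2(C)[C@@H](O)[C@H](O)C=C | intermediate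
32 | 2,3,8,11,14-pentaol (9-OTBS and 20-OAc kept) | C/C([I])=C/[C@@H]1OC(=O)[C@H](C)[C@@]1(O)[C@@H](O[Si](C)(C)C(C)(C)C)[C@H]2[C@](O)(COC(C)=O)CC[C@H](O)[C@]2(C)[C@@H](O)[C@H](O)C=C | intermediate
33 | 2,3,14,20-tetraacetate (8-OH and 11-OH free; 9-OTBS; terminal alkene) | C/C([I])=C/[C@@H]1OC(=O)[C@H](C)[C@@]1(O)[C@@H](O[Si](C)(C)C(C)(C)C)[C@H]2[C@](O)(COC(C)=O)CC[C@H](OC(C)=O)[C@]2(C)[C@@H](OC(C)=O)[C@H](OC(C)=O)C=C | intermediate
34 | C4 aldehyde of 33 (terminal CH2 cleaved) | C/C([I])=C/[C@@H]1OC(=O)[C@H](C)[C@@]1(O)[C@@H](O[Si](C)(C)C(C)(C)C)[C@H]2[C@](O)(COC(C)=O)CC[C@H](OC(C)=O)[C@]2(C)[C@@H](OC(C)=O)[C@H](OC(C)=O)C=O | intermediate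
35 | ten-membered carbocycle: 4-hydroxy (both epimers), (Z)-5,6-alkene with C16 methyl, 8-OH, 9-OTBS, 11-OH, 2,3,14,20-tetraacetate, 7,19-lactone | C/C(=C/[C@@H]1OC(=O)[C@H](C)[C@@]1(O)[C@@H](O[Si](C)(C)C(C)(C)C)[C@H]2[C@](O)(COC(C)=O)CC[C@H](OC(C)=O)[C@]2(C)[C@@H](OC(C)=O)[C@@H]3OC(C)=O)C3O | intermediate
36 | 4,8-epoxy-bridged 5-ene (4R; C16 methyl on C5; 9-OTBS) | CC=1[C@H]2O[C@]3([C@@H](C)C(=O)O[C@H]3C1)[C@@H](O[Si](C)(C)C(C)(C)C)[C@H]1[C@](O)(COC(C)=O)CC[C@H](OC(C)=O)[C@]1(C)[C@@H](OC(C)=O)[C@@H]2OC(C)=O | intermediate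
37 | 9-O-TBS ether of 38 (6S chloride, exocyclic C5=C16) | C=C1[C@H]2O[C@]3([C@@H](C)C(=O)O[C@H]3[C@H]1Cl)[C@@H](O[Si](C)(C)C(C)(C)C)[C@H]1[C@](O)(COC(C)=O)CC[C@H](OC(C)=O)[C@]1(C)[C@@H](OC(C)=O)[C@@H]2OC(C)=O | intermediate
38 | CNP0190959.1: (1R,2R,3R,4R,6S,7R,8R,9S,10S,11S,14S,17R)-2,3,14,20-tetraacetoxy-6-chloro-4,8-epoxy-9,11-dihydroxybriar-5(16)-ene 7,19-lactone | C=C1[C@H]2O[C@]3([C@@H](C)C(=O)O[C@H]3[C@H]1Cl)[C@@H](O)[C@H]1[C@](O)(COC(C)=O)CC[C@H](OC(C)=O)[C@]1(C)[C@@H](OC(C)=O)[C@@H]2OC(C)=O | target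

**Step count and risks**
Total step count: 26. Longest linear sequence: 20 steps (steps 7–12, then 13–26). The enone branch (steps 1–4) and the iodo‑enal branch (steps 5–6) are convergent.

Most likely to fail:

Step 13 (three‑component coupling). The cuprate must add to a hindered β,β‑disubstituted enone, and the aldol with a neopentyl α‑silyloxy aldehyde must give the syn C9/C10 relationship; the new 9‑alkoxide could also migrate the lactone. Fallback: set out from 6 and trap the conjugate‑addition enolate with Me2CuLi/TMSCl/Et3N (THF, −78 °C) as the trimethylsilyl enol ether F1, which is isolated. F1 is then joined to 22 in a Mukaiyama aldol (BF3·OEt2, CH2Cl2, −78 °C; open transition state, Lewis acid in place of a metal enolate), which comes back to the route at 25.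

Step 23 (Nozaki–Hiyama–Kishi closure of the ten‑membered ring). Transannular strain, oligomerisation and acetate migration onto the new chromium alkoxide are the dangers. Fallback: set out from 34 and change the ring closure to a ketone synthesis. Me3SnSnMe3/Pd(PPh3)4 gives the alkenylstannane aldehyde F2. NaClO2/NaH2PO4/2‑methylbut‑2‑ene gives the carboxylic acid F3. 2,2'‑Dipyridyl disulfide/PPh3 gives the S‑(2‑pyridyl) thioester F4. Intramolecular thioester–stannane coupling (Pd2(dba)3, tri(2‑furyl)phosphine, CuO2C(2‑thienyl), THF, high dilution) closes the ring as the macrocyclic C4 enone F5. Luche reduction (NaBH4, CeCl3·7H2O, MeOH, −78 °C) then comes back at 35; either C4 epimer serves.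

Step 24 (transannular etherification). The allylic alcohol is deactivated by the neighbouring 3‑acetate, and other oxygen nucleophiles (11‑OH, acetate participation) may compete with the tertiary 8‑OH. Fallback: set out from 35 and convert the secondary allylic 4‑OH with ClCO2Me/pyridine into the allylic methyl carbonate F6. Pd2(dba)3·CHCl3/PPh3 in THF then ionises it as a π‑allyl complex of zerovalent palladium, which the 8‑OH attacks at C4 to close the tetrahydropyran; the sequence comes back at 36. This net‑retention pathway uses the C4 epimer whose carbonate is cis to the 8‑OH.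

Further compounds
F1 | step 13 | trimethylsilyl enol ether of the methyl adduct of 6 (C11–OTMS, C10=C11) | C[Si](C)(C)OC1=C[C@@](C)(C2SCCCS2)[C@@H](O[Si](CC)(CC)CC)CC1
F2 | step 23 | alkenyl(trimethyl)stannane analogue of 34 (SnMe3 in place of iodine, Z retained) | C/C([Sn](C)(C)C)=C/[C@@H]1OC(=O)[C@H](C)[C@@]1(O)[C@@H](O[Si](C)(C)C(C)(C)C)[C@H]2[C@](O)(COC(C)=O)CC[C@H](OC(C)=O)[C@]2(C)[C@@H](OC(C)=O)[C@H](OC(C)=O)C=O
F3 | step 23 | C4 carboxylic acid of F2 | C/C([Sn](C)(C)C)=C/[C@@H]1OC(=O)[C@H](C)[C@@]1(O)[C@@H](O[Si](C)(C)C(C)(C)C)[C@H]2[C@](O)(COC(C)=O)CC[C@H](OC(C)=O)[C@]2(C)[C@@H](OC(C)=O)[C@H](OC(C)=O)C(=O)O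
F4 | step 23 | S-(2-pyridyl) thioester of F3 | C/C([Sn](C)(C)C)=C/[C@@H]1OC(=O)[C@H](C)[C@@]1(O)[C@@H](O[Si](C)(C)C(C)(C)C)[C@H]2[C@](O)(COC(C)=O)CC[C@H](OC(C)=O)[C@]2(C)[C@@H](OC(C)=O)[C@H](OC(C)=O)C(=O)Sc1ccccn1
F5 | step 23 | macrocyclic C4 enone (4-oxo analogue of 35) | C/C(=C/[C@@H]1OC(=O)[C@H](C)[C@@]1(O)[C@@H](O[Si](C)(C)C(C)(C)C)[C@H]2[C@](O)(COC(C)=O)CC[C@H](OC(C)=O)[C@]2(C)[C@@H](OC(C)=O)[C@@H]3OC(C)=O)C3=O
F6 | step 24 | 4-O-(methoxycarbonyl) derivative of 35 (allylic methyl carbonate) | C/C(=C/[C@@H]1OC(=O)[C@H](C)[C@@]1(O)[C@@H](O[Si](C)(C)C(C)(C)C)[C@H]2[C@](O)(COC(C)=O)CC[C@H](OC(C)=O)[C@]2(C)[C@@H](OC(C)=O)[C@@H]3OC(C)=O)C3OC(=O)OC
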